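Compound numbers refer to the compound list after the steps.

## Analysis of the target

Compound 21 is a flavone: a benzene ring A fused through C4a and C8a to the 4-pyranone ring C, which carries the aryl ring B at C2. Ring A bears hydroxyls at C5 and C7 and a methoxyl at C8, with C6 unsubstituted; ring B bears a hydroxyl at C2' and methoxyls at C4' and C5'. There is no stereocentre, so every selectivity question is one of position. The sensitive elements are the three phenols (the C5 hydroxyl is hydrogen-bonded to the C4 carbonyl), two electron-rich arenes open to oxidation and electrophilic attack, and the pyranone, which nucleophiles can open at C2. With a free C5 hydroxyl, such an opening under strong acid can reclose through the other oxygen and move the methoxyl from C8 to C6 (Wessely–Moser rearrangement). The difficulty is twofold: three hydroxyls must be distinguished from three methoxyls on two rings, and the single methoxyl of ring A must end at C8 and not at C6, two positions that both neighbour the C7 oxygen. The strategy rests on one feature: C8a (bearing O1) and C4a (bearing the acyl carbon C4) are adjacent ring A carbons with unlike neighbours, the oxygenated C5 beside C4a and C8 beside C8a. Ring A can therefore enter as an aryne across C4a–C8a, and an O–C(acyl) unit can be added across it in a direction fixed by the substituents at C5 and C8.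

## Retrosynthetic reasoning

**21 from 20.** The three phenolic O–H groups are traced back to benzyl ethers. Every future hydroxyl is carried as a benzyl ether and every future methoxyl as a methyl ether, so one neutral hydrogenolysis at the end separates the two sets. Neutral conditions matter because the C5 hydroxyl, once free, makes the pyranone prone to acid-triggered opening and reclosure that would exchange C8 and C6.

**20 from 19 and 18.** The C8–O bond is cut, first to the C8 iodide 19 and then to the C8 silane 18. The methoxyl is not carried through the ring-forming step on purpose. With an alkoxy group at C8 as well as at C5, both flanks of the aryne would pull in opposite directions and the addition would lose its bias. Silicon at C8 polarises the aryne in the required sense and can afterwards be replaced ipso at exactly that carbon. The forward steps are an ipso-iododesilylation and a copper-mediated C–O coupling.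

**18 from 10 and 15.** This is the central disconnection: O1–C8a, C4–C4a and O1–C2 are cut together, which removes ring C. Ring A becomes the aryne released from the bis-silyl triflate 10, and C2, C3, C4 and ring B come from the arylpropiolic acid 15. The cut is made here because neither partner needs a regiochemical decision in its own synthesis. The forward reaction must add the carboxylate oxygen to the future C8a, shift the acyl group to C4a, and close the pyranone by addition of the resulting phenoxide to the ynone.

**10 from 8, 2 and 1.** The S–O bond of the triflate and the two C–Si bonds are cut. The phenol oxygen of 1 is turned into a carbamate that directs lithiation to the two positions lying between it and a benzyloxy group. Because 1 is symmetric, these positions are equivalent and the two silylations need no differentiation. Both are carried out in one flask: the nitrogen of 2 is silylated once, and this temporary protection stays in place through the first lithiation–silylation, so the second cycle follows directly and only 8 is isolated. An N-isopropyl carbamate (2) is chosen because it is removed by elimination from the deprotonated nitrogen, not by attack at a carbonyl that is shielded by two silyl groups in 8.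

**15 from 13, 12 and 11.** The C–CO2H bond and the alkyne are cut back to the aldehyde carbon of 11. The phenol of 11 is benzylated (12), the aldehyde is homologated to the dibromoalkene 13, and the acetylide formed from 13 is carboxylated in the same flask.

## Alternatives that were turned down

**Alternative 1:** Ring C is disconnected at C4–C4a only. The precursor is the 4-aryloxycoumarin A2, whose lactone carbonyl is to become C4 and whose ring oxygen is to become the C2' hydroxyl. In the forward key step a strong acid would make the lactone carbonyl acylate the aryloxy ring ortho to the ether oxygen, closing ring C and opening the lactone to give A1.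
- For: the C8 methoxyl is in place from the start and the C2' hydroxyl is released by the key step itself, so the endgame would be one hydrogenolysis. On endgame length this alternative is stronger than the chosen route.
- Against: a lactone carbonyl conjugated to an enol ether is a weak acylating agent and needs forcing acid. Benzyl ethers on a phloroglucinol-type ring are cleaved or migrate to carbon under such conditions, and a freed C5 hydroxyl in acid opens the way to C8/C6 scrambling. The aryloxy half of A2 is a phenol with three different oxygen substituents that itself needs a multistep, regiocontrolled preparation.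
- Comparison: the chosen route spends two more steps after ring closure, but its ring-forming step runs under fluoride in an aprotic solvent, where benzyl ethers are inert, and its ring A partner comes from a symmetric commercial phenol.

**Alternative 2:** Ring A is disconnected at C7–C8 and C5–C6 and built onto a preformed pyranone. The precursor is the pyranone ester A4, whose methoxymethyl carbon is the future C8 and whose ester carbon is the future C5. In the forward key step LiN(i-Pr)2 would deprotonate the methoxymethyl group, the anion would be acylated by ethyl acetate A5 (supplying C7 and C6), and the new methyl ketone enolate would condense onto the ester to give A3.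
- For: every oxygen of ring A is placed by construction, the C8 methoxyl needs no late introduction, and A3 carries only one benzyl group, so the endgame is again a single step. On these points it is stronger than the chosen route.
- Against: A5 is enolisable and would be deprotonated by the vinylogous anion or condense with itself. The first acylation product is more acidic than A4 and quenches a second equivalent of anion. The 4-pyranone is open to nucleophilic attack at C2 and C6. A4 is a trisubstituted pyranone that needs its own multistep assembly. Several uncertain operations would therefore precede the key step as well as lie within it.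
- Comparison: the chosen route concentrates its uncertainty in one step and reaches both partners by standard aromatic chemistry.

**Alternative 3:** Ring C is disconnected at C4a–C4, C4–C3 and O1–C2 into the iodophenol A7, carbon monoxide A9 and the arylalkyne A8. In the forward key step PdCl2(PPh3)2 with Et2NH would effect carbonylative coupling of A7 with A8 and cyclisation of the resulting ynone to A6, which has the same structure as 20.
- For: this three-component annulation is well precedented, it is as convergent as the chosen route, A8 is one step from 13, and it reaches the stage of 20 without the iododesilylation and methoxylation steps. On precedent and on endgame length it is stronger.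
- Against: the regiochemical problem is moved into A7, a benzene with five substituents of four kinds. Its iodine would have to be introduced ortho to the hydroxyl on a ring whose other free position, between the two benzyloxy groups, is equally activated. The iodide is flanked on both sides, which slows oxidative addition and carbon monoxide insertion, and non-carbonylative coupling to a benzofuran and five-membered closure to an aurone are known competing paths.
- Comparison: the chosen route avoids A7. Its ring A partner is made from symmetric 1 by two equivalent silylations, and the silicon left over after the annulation is the handle that fixes the methoxyl at C8.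

Key step: step 7

Assumption: 1 and 11 are taken as purchasable; the benzyl ethers of 1 are taken to tolerate n-BuLi/TMEDA at −78 °C for the time needed to lithiate a position activated by two oxygen groups.

## Route

**Step 1**
Reactants: 1 3,5-bis(benzyloxy)phenol
Product: 2 3,5-bis(benzyloxy)phenyl N-isopropylcarbamate
Conditions: i-PrNCO, Et3N (cat.), CH2Cl2, rt
Reagents that add atoms: isopropyl isocyanate, CC(C)N=C=O
Why: Base-catalysed addition of a phenol to an isocyanate gives the N-monoalkyl carbamate, which serves as directing group and is later removable by elimination.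

**Step 2**
Reactants: 2 3,5-bis(benzyloxy)phenyl N-isopropylcarbamate
Product: 8 3,5-bis(benzyloxy)-2,6-bis(trimethylsilyl)phenyl N-isopropylcarbamate, via N-silyl carbamate 3 (not isolated), via ortho-lithiated N-silyl carbamate 4 (not isolated), via N-silyl 2-silyl carbamate 5 (not isolated), via 6-lithio N-silyl 2-silyl carbamate 6 (not isolated), via N-silyl 2,6-disilyl carbamate 7 (not isolated)
Conditions: TMSOTf (1.1 equiv), TMEDA, Et2O, 0 °C to rt; n-BuLi (2.2 equiv), TMEDA, −78 °C; TMSCl (1.2 equiv), −78 to 0 °C; n-BuLi (1.3 equiv), −78 °C; TMSCl (excess), −78 °C to rt; sat. aq. NH4Cl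
Reagents that add atoms: chlorotrimethylsilane, C[Si](C)(C)Cl
Why: Directed ortho-metalation run twice in one flask: N-silylation blocks the N–H so that the carbamate cannot eliminate, n-BuLi/TMEDA (one equivalent of which neutralises the TMEDA triflate salt) lithiates between the carbamate and a benzyloxy group where two directing groups cooperate (C2 and C6 are equivalent), and TMSCl traps aryllithium 4 to give 5. Because the N-silyl group of 5 is still in place, a second charge of n-BuLi should lithiate the remaining position next to the carbamate in preference to C4, which lies between two benzyloxy groups but lacks the stronger carbamate director, and TMSCl gives 7. The first TMSCl charge is kept near stoichiometric so that it does not consume the second charge of base, and aqueous work-up removes the N-silyl group.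

**Step 3**
Reactants: 8 3,5-bis(benzyloxy)-2,6-bis(trimethylsilyl)phenyl N-isopropylcarbamate
Product: 10 3,5-bis(benzyloxy)-2,6-bis(trimethylsilyl)phenyl trifluoromethanesulfonate, via 3,5-bis(benzyloxy)-2,6-bis(trimethylsilyl)phenol 9 (not isolated)
Conditions: DBU, Et2NH, MeCN, 40 °C; then PhNTf2, rt
Reagents that add atoms: N-phenylbis(trifluoromethanesulfonimide), O=S(=O)(N(c1ccccc1)S(=O)(=O)C(F)(F)F)C(F)(F)F
Why: E1cB cleavage of the N–H carbamate (DBU removes the proton, the aryloxide leaves, Et2NH traps the isocyanate as a urea) needs no attack at the carbonyl shielded by two silyl groups; the phenoxide is then O-triflated in the same flask under basic conditions that spare the acid-labile aryl–silicon bonds.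

**Step 4**
Reactants: 11 2-hydroxy-4,5-dimethoxybenzaldehyde
Product: 12 2-(benzyloxy)-4,5-dimethoxybenzaldehyde
Conditions: BnBr, K2CO3, DMF, rt
Reagents that add atoms: benzyl bromide, BrCc1ccccc1
Why: Williamson etherification of the phenoxide; the benzyl group masks the future C2' hydroxyl in the same way as the ring A hydroxyls.

**Step 5**
Reactants: 12 2-(benzyloxy)-4,5-dimethoxybenzaldehyde
Product: 13 1-(benzyloxy)-2-(2,2-dibromoethenyl)-4,5-dimethoxybenzene
Conditions: CBr4, PPh3, CH2Cl2, 0 °C
Reagents that add atoms: carbon tetrabromide, BrC(Br)(Br)Br
Why: First stage of the Corey–Fuchs reaction; the dibromomethylene ylide formed from CBr4 and PPh3 olefinates the aldehyde in a Wittig-type reaction.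

**Step 6**
Reactants: 13 1-(benzyloxy)-2-(2,2-dibromoethenyl)-4,5-dimethoxybenzene
Product: 15 3-[2-(benzyloxy)-4,5-dimethoxyphenyl]prop-2-ynoic acid, via lithium arylacetylide 14 (not isolated)
Conditions: n-BuLi (2.2 equiv), THF, −78 °C; CO2, −78 °C to rt; 1 M HCl
Reagents that add atoms: carbon dioxide, O=C=O
Why: Second stage of the Corey–Fuchs reaction (bromine–lithium exchange, Fritsch–Buttenberg–Wiechell shift and deprotonation give the lithium acetylide), followed by carboxylation of the acetylide; the exchange at −78 °C is far faster than any attack on the benzyl ether.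

**Step 7**
Reactants: 10 3,5-bis(benzyloxy)-2,6-bis(trimethylsilyl)phenyl trifluoromethanesulfonate; 15 3-[2-(benzyloxy)-4,5-dimethoxyphenyl]prop-2-ynoic acid
Product: 18 5,7-bis(benzyloxy)-2-[2-(benzyloxy)-4,5-dimethoxyphenyl]-8-(trimethylsilyl)-4H-chromen-4-one, via 3,5-bis(benzyloxy)-6-(trimethylsilyl)benzyne 16 (not isolated), via 2-hydroxyaryl ynone 17 (not isolated)
Conditions: CsF (4 equiv), THF, 125 °C (sealed tube); 10 (1.5 equiv)
Reagents that add atoms: none
Why: Fluoride removes one of the two silyl groups of 10, which are equivalent by the mirror plane through the triflate carbon, and triflate leaves, so only aryne 16 can form, while 15 is present as its cesium carboxylate. The carboxylate oxygen adds to the aryne carbon that becomes C8a: the C5 benzyloxy group directs a nucleophile to the distal aryne carbon so that the negative charge develops at C4a next to oxygen, and the electropositive silyl group at C8 makes its own neighbour the more electrophilic aryne carbon, so both flanking groups select the same carbon. The aryl anion at C4a attacks the adjacent ester carbonyl through a four-membered alkoxide that opens to the 2-acylphenoxide 17, a net insertion of the aryne into the acyl C–O bond that forms O1–C8a and C4–C4a. The phenoxide oxygen then adds to the β-carbon of the ynone in a 6-endo-dig oxa-Michael closure that forms O1–C2 and ring C; 5-exo-dig closure to an aurone would require attack at the α-carbon against the polarity of the ynone. The proton of the acid ends at C3, so no further reagent enters the product. The closest known reaction type is the insertion of arynes from 2-silylaryl triflates into the C–O bond of carboxylic acids, which gives flavones with 3-arylpropiolic acids, together with the release of 3-silylarynes from 2,6-bis(silyl)aryl triflates. The step needs the acyl shift to outrun protonation of the aryl anion, which heat and the sparingly soluble fluoride in THF favour, and it needs the C8 silyl group to survive, which is reasonable because that carbon has no leaving group beside it once the aryne is consumed. No stereocentre is formed.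

**Step 8**
Reactants: 18 5,7-bis(benzyloxy)-2-[2-(benzyloxy)-4,5-dimethoxyphenyl]-8-(trimethylsilyl)-4H-chromen-4-one
Product: 19 5,7-bis(benzyloxy)-2-[2-(benzyloxy)-4,5-dimethoxyphenyl]-8-iodo-4H-chromen-4-one
Conditions: ICl (1.05 equiv), CH2Cl2, −78 to 0 °C
Reagents that add atoms: iodine monochloride, ClI
Why: Electrophilic ipso-iododesilylation; attack at the silicon-bearing C8 gives a cation stabilised by the β-silicon effect and by O1 and the C7 and C5 oxygens, and chloride removes silicon, so one equivalent at low temperature should leave C6 and ring B untouched.

**Step 9**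
Reactants: 19 5,7-bis(benzyloxy)-2-[2-(benzyloxy)-4,5-dimethoxyphenyl]-8-iodo-4H-chromen-4-one
Product: 20 5,7-bis(benzyloxy)-2-[2-(benzyloxy)-4,5-dimethoxyphenyl]-8-methoxy-4H-chromen-4-one
Conditions: NaOMe, CuI (cat.), MeOH–DMF, 100 °C
Reagents that add atoms: sodium methoxide, C[O-].[Na+]
Why: Ullmann-type copper-mediated C–O coupling replaces iodide by methoxide at C8; any reversible addition of methoxide at C2 can only return to the same flavone, because O1 is the one oxygen able to reclose while the C5 oxygen is benzylated.

**Step 10**
Reactants: 20 5,7-bis(benzyloxy)-2-[2-(benzyloxy)-4,5-dimethoxyphenyl]-8-methoxy-4H-chromen-4-one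
Product: 21 5,7-dihydroxy-2-(2-hydroxy-4,5-dimethoxyphenyl)-8-methoxy-4H-chromen-4-one
Conditions: H2 (1 atm), 10% Pd/C, EtOAc–MeOH, rt
Reagents that add atoms: none
Why: Catalytic hydrogenolysis cleaves the three benzylic C–O bonds under neutral conditions and leaves the methyl ethers alone; the reaction is stopped when the benzyl ethers are consumed so that the C2–C3 double bond is not saturated.

## Compound list

1 | 3,5-bis(benzyloxy)phenol | Oc1cc(OCc2ccccc2)cc(OCc2ccccc2)c1 | starting material
2 | 3,5-bis(benzyloxy)phenyl N-isopropylcarbamate | CC(C)NC(=O)Oc1cc(OCc2ccccc2)cc(OCc2ccccc2)c1 | intermediate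
3 | 3,5-bis(benzyloxy)phenyl N-isopropyl-N-(trimethylsilyl)carbamate (formed in the flask, not isolated) | CC(C)N([Si](C)(C)C)C(=O)Oc1cc(OCc2ccccc2)cc(OCc2ccccc2)c1 | intermediate
4 | 3,5-bis(benzyloxy)-2-lithiophenyl N-isopropyl-N-(trimethylsilyl)carbamate (formed in the flask, not isolated) | CC(C)N([Si](C)(C)C)C(=O)Oc1cc(OCc2ccccc2)cc(OCc2ccccc2)c1[Li] | intermediate
5 | 3,5-bis(benzyloxy)-2-(trimethylsilyl)phenyl N-isopropyl-N-(trimethylsilyl)carbamate (formed in the flask, not isolated) | CC(C)N([Si](C)(C)C)C(=O)Oc1cc(OCc2ccccc2)cc(OCc2ccccc2)c1[Si](C)(C)C | intermediate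
6 | 3,5-bis(benzyloxy)-2-lithio-6-(trimethylsilyl)phenyl N-isopropyl-N-(trimethylsilyl)carbamate (formed in the flask, not isolated) | CC(C)N([Si](C)(C)C)C(=O)Oc1c([Li])c(OCc2ccccc2)cc(OCc2ccccc2)c1[Si](C)(C)C | intermediate
7 | 3,5-bis(benzyloxy)-2,6-bis(trimethylsilyl)phenyl N-isopropyl-N-(trimethylsilyl)carbamate (formed in the flask, not isolated) | CC(C)N([Si](C)(C)C)C(=O)Oc1c([Si](C)(C)C)c(OCc2ccccc2)cc(OCc2ccccc2)c1[Si](C)(C)C | intermediate
8 | 3,5-bis(benzyloxy)-2,6-bis(trimethylsilyl)phenyl N-isopropylcarbamate | CC(C)NC(=O)Oc1c([Si](C)(C)C)c(OCc2ccccc2)cc(OCc2ccccc2)c1[Si](C)(C)C | intermediate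
9 | 3,5-bis(benzyloxy)-2,6-bis(trimethylsilyl)phenol (present as its DBU salt, not isolated) | Oc1c([Si](C)(C)C)c(OCc2ccccc2)cc(OCc2ccccc2)c1[Si](C)(C)C | intermediate
10 | 3,5-bis(benzyloxy)-2,6-bis(trimethylsilyl)phenyl trifluoromethanesulfonate | C[Si](C)(C)c1c(OCc2ccccc2)cc(OCc2ccccc2)c([Si](C)(C)C)c1OS(=O)(=O)C(F)(F)F | intermediate
11 | 2-hydroxy-4,5-dimethoxybenzaldehyde | COc1cc(O)c(C=O)cc1OC | starting material
12 | 2-(benzyloxy)-4,5-dimethoxybenzaldehyde | COc1cc(OCc2ccccc2)c(C=O)cc1OC | intermediate
13 | 1-(benzyloxy)-2-(2,2-dibromoethenyl)-4,5-dimethoxybenzene | COc1cc(OCc2ccccc2)c(C=C(Br)Br)cc1OC | intermediate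
14 | {[2-(benzyloxy)-4,5-dimethoxyphenyl]ethynyl}lithium (formed in the flask, not isolated) | [Li]C#Cc1cc(OC)c(OC)cc1OCc1ccccc1 | intermediate
15 | 3-[2-(benzyloxy)-4,5-dimethoxyphenyl]prop-2-ynoic acid | OC(=O)C#Cc1cc(OC)c(OC)cc1OCc1ccccc1 | intermediate
16 | 3,5-bis(benzyloxy)-6-(trimethylsilyl)benzyne (formed in the flask, not isolated) | C[Si](C)(C)C1=C(OCc2ccccc2)C=C(OCc2ccccc2)C#C1 | intermediate
17 | 1-[4,6-bis(benzyloxy)-2-hydroxy-3-(trimethylsilyl)phenyl]-3-[2-(benzyloxy)-4,5-dimethoxyphenyl]prop-2-yn-1-one (present as its cesium phenoxide, not isolated) | C[Si](C)(C)c1c(O)c(C(=O)C#Cc2cc(OC)c(OC)cc2OCc2ccccc2)c(OCc2ccccc2)cc1OCc1ccccc1 | intermediate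
18 | 5,7-bis(benzyloxy)-2-[2-(benzyloxy)-4,5-dimethoxyphenyl]-8-(trimethylsilyl)-4H-chromen-4-one | C[Si](C)(C)c1c(OCc2ccccc2)cc(OCc2ccccc2)c2c1oc(-c1cc(OC)c(OC)cc1OCc1ccccc1)cc2=O | intermediate
19 | 5,7-bis(benzyloxy)-2-[2-(benzyloxy)-4,5-dimethoxyphenyl]-8-iodo-4H-chromen-4-one | Ic1c(OCc2ccccc2)cc(OCc2ccccc2)c2c1oc(-c1cc(OC)c(OC)cc1OCc1ccccc1)cc2=O | intermediate
20 | 5,7-bis(benzyloxy)-2-[2-(benzyloxy)-4,5-dimethoxyphenyl]-8-methoxy-4H-chromen-4-one | COc1c(OCc2ccccc2)cc(OCc2ccccc2)c2c1oc(-c1cc(OC)c(OC)cc1OCc1ccccc1)cc2=O | intermediate
21 | 5,7-dihydroxy-2-(2-hydroxy-4,5-dimethoxyphenyl)-8-methoxy-4H-chromen-4-one | COc1cc(O)c(-c2cc(=O)c3c(O)cc(O)c(OC)c3o2)cc1OC | target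

## Step count and least certain steps

Total step count: 10. Longest linear sequence: 7 (steps 1 to 3, then 7 to 10); the acid 15 is made in 3 steps in parallel (steps 4 to 6).

**Step 7 (key step).** Three processes may divert it.
- Protonation of the aryl anion at C4a before the acyl shift would stop the sequence at a simple aryl ester.
- Fluoride-induced loss of the C8 silyl group at 125 °C would erase the marker for the methoxyl.
- Attack at the other aryne carbon is conceivable because the bulk of the silyl group beside C8a opposes the two polar effects.

The fallback uses known chemistry and does not involve an aryne. Aldehyde 12 is condensed with 1-[2,4-bis(benzyloxy)-6-hydroxyphenyl]ethan-1-one F1, which is available by dibenzylation of 2,4,6-trihydroxyacetophenone (KOH, EtOH, Claisen–Schmidt condensation), to the chalcone (E)-1-[2,4-bis(benzyloxy)-6-hydroxyphenyl]-3-[2-(benzyloxy)-4,5-dimethoxyphenyl]prop-2-en-1-one F2. F2 is cyclised and dehydrogenated (catalytic I2, DMSO, heat) to 5,7-bis(benzyloxy)-2-[2-(benzyloxy)-4,5-dimethoxyphenyl]-4H-chromen-4-one F3. Electrophilic iodination of F3 (N-iodosuccinimide, catalytic CF3CO2H, MeCN), which for fully O-alkylated 5,7-dioxygenated flavones is expected at C8, returns to the route at 19. This path relies on the inherent C8 preference instead of a placed marker, and iodination at C6 or on ring B is its weak point.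

**Step 2.** Benzylic deprotonation of a benzyl ether followed by [1,2]-Wittig rearrangement, or lithiation at C4 between the two benzyloxy groups, may compete with the directed lithiation in either cycle. The second cycle may also stop short if residual TMSCl consumes the second charge of base. The fallback changes the directing group and the base and sets out from 1. Carbamoylation with Et2NCOCl gives 3,5-bis(benzyloxy)phenyl N,N-diethylcarbamate F4. Treatment with LiN(i-Pr)2 in the presence of TMSCl at −78 °C (in situ quench with an amide base that does not attack benzyl ethers) should silylate both ortho positions in one operation and give 3,5-bis(benzyloxy)-2,6-bis(trimethylsilyl)phenyl N,N-diethylcarbamate F5. Reduction with LiAlH4 in THF releases the phenol 9, here isolated, which is triflated with PhNTf2 and base to rejoin the route at 10. The price is a reductive cleavage at a crowded carbamate.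

**Step 9.** Reduction of the C–I bond to C–H under the CuI/NaOMe conditions, or degradation of the pyranone by methoxide at 100 °C, may lower the conversion. The fallback forms the C8–O bond by oxidation and the O–CH3 bond last, and sets out from 19. Miyaura borylation (bis(pinacolato)diboron, PdCl2(dppf), KOAc, dioxane) gives 5,7-bis(benzyloxy)-2-[2-(benzyloxy)-4,5-dimethoxyphenyl]-8-(4,4,5,5-tetramethyl-1,3,2-dioxaborolan-2-yl)-4H-chromen-4-one F6. Oxidation with NaBO3·4H2O in THF–water gives 5,7-bis(benzyloxy)-2-[2-(benzyloxy)-4,5-dimethoxyphenyl]-8-hydroxy-4H-chromen-4-one F7. Methylation (MeI, K2CO3, acetone) returns to the route at 20.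

**Step 10.** Saturation of the C2–C3 double bond to the flavanone, or incomplete cleavage of one benzyl ether, may occur. The fallback replaces reduction by Lewis-acid cleavage and goes from 20 directly to 21: BCl3 with pentamethylbenzene as cation trap in CH2Cl2 at −78 °C removes the benzyl groups and leaves the double bond and the methyl ethers, none of which is peri to the carbonyl. No new compound arises on this path (F0).

## Further compounds

F1 | step 7 | 1-[2,4-bis(benzyloxy)-6-hydroxyphenyl]ethan-1-one | CC(=O)c1c(O)cc(OCc2ccccc2)cc1OCc1ccccc1
F2 | step 7 | (E)-1-[2,4-bis(benzyloxy)-6-hydroxyphenyl]-3-[2-(benzyloxy)-4,5-dimethoxyphenyl]prop-2-en-1-one | O=C(/C=C/c1cc(OC)c(OC)cc1OCc1ccccc1)c1c(O)cc(OCc2ccccc2)cc1OCc1ccccc1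
F3 | step 7 | 5,7-bis(benzyloxy)-2-[2-(benzyloxy)-4,5-dimethoxyphenyl]-4H-chromen-4-one | O=c1cc(-c2cc(OC)c(OC)cc2OCc2ccccc2)oc2cc(OCc3ccccc3)cc(OCc3ccccc3)c12
F4 | step 2 | 3,5-bis(benzyloxy)phenyl N,N-diethylcarbamate | CCN(CC)C(=O)Oc1cc(OCc2ccccc2)cc(OCc2ccccc2)c1
F5 | step 2 | 3,5-bis(benzyloxy)-2,6-bis(trimethylsilyl)phenyl N,N-diethylcarbamate | CCN(CC)C(=O)Oc1c([Si](C)(C)C)c(OCc2ccccc2)cc(OCc2ccccc2)c1[Si](C)(C)C
F6 | step 9 | 5,7-bis(benzyloxy)-2-[2-(benzyloxy)-4,5-dimethoxyphenyl]-8-(4,4,5,5-tetramethyl-1,3,2-dioxaborolan-2-yl)-4H-chromen-4-one | CC1(C)OB(OC1(C)C)c1c(OCc2ccccc2)cc(OCc2ccccc2)c2c1oc(-c1cc(OC)c(OC)cc1OCc1ccccc1)cc2=O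
F7 | step 9 | 5,7-bis(benzyloxy)-2-[2-(benzyloxy)-4,5-dimethoxyphenyl]-8-hydroxy-4H-chromen-4-one | Oc1c(OCc2ccccc2)cc(OCc2ccccc2)c2c1oc(-c1cc(OC)c(OC)cc1OCc1ccccc1)cc2=O
F0 | step 10 | none | none
A1 | alternative 1 | 5,7-bis(benzyloxy)-2-(2-hydroxy-4,5-dimethoxyphenyl)-8-methoxy-4H-chromen-4-one | COc1c(OCc2ccccc2)cc(OCc2ccccc2)c2c1oc(-c1cc(OC)c(OC)cc1O)cc2=O
A2 | alternative 1 | 4-[3,5-bis(benzyloxy)-2-methoxyphenoxy]-6,7-dimethoxy-2H-chromen-2-one | COc1cc2oc(=O)cc(Oc3cc(OCc4ccccc4)cc(OCc4ccccc4)c3OC)c2cc1OC
A3 | alternative 2 | 2-[2-(benzyloxy)-4,5-dimethoxyphenyl]-5,7-dihydroxy-8-methoxy-4H-chromen-4-one | COc1c(O)cc(O)c2c1oc(-c1cc(OC)c(OC)cc1OCc1ccccc1)cc2=O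
A4 | alternative 2 | ethyl 6-[2-(benzyloxy)-4,5-dimethoxyphenyl]-2-(methoxymethyl)-4-oxo-4H-pyran-3-carboxylate | CCOC(=O)c1c(COC)oc(-c2cc(OC)c(OC)cc2OCc2ccccc2)cc1=O
A5 | alternative 2 | ethyl acetate | CCOC(C)=O
A6 | alternative 3 | 5,7-bis(benzyloxy)-2-[2-(benzyloxy)-4,5-dimethoxyphenyl]-8-methoxy-4H-chromen-4-one | COc1c(OCc2ccccc2)cc(OCc2ccccc2)c2c1oc(-c1cc(OC)c(OC)cc1OCc1ccccc1)cc2=O
A7 | alternative 3 | 3,5-bis(benzyloxy)-2-iodo-6-methoxyphenol | COc1c(O)c(I)c(OCc2ccccc2)cc1OCc1ccccc1
A8 | alternative 3 | 1-(benzyloxy)-2-ethynyl-4,5-dimethoxybenzene | C#Cc1cc(OC)c(OC)cc1OCc1ccccc1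
A9 | alternative 3 | carbon monoxide | [C-]#[O+]
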